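## Structural features

The target is a depside without any stereocentre: ring A and ring B are joined by one aryl ester whose carbonyl carbon sits on C-A1 and whose oxygen sits on C-B4 (ring positions are written C-A1 to C-A6 and C-B1 to C-B6; bare labels such as A1 are kept for compounds of the alternatives). Ring A carries a free hydroxyl at C-A2, a methyl ether at C-A4 and a 2-oxoheptyl chain at C-A6, so the acyl carbon on C-A1 is flanked on both sides. Ring B is olivetolic acid (carboxyl on C-B1, hydroxyl on C-B2, pentyl on C-B6) acylated on the oxygen at C-B4. Three groups are fragile: the aryl ester, which is an activated acyl group; the benzylic ketone, whose enol or hemiketal oxygen can close onto that ester to give an isocoumarin and expel ring B; and the salicylic acid of ring B, which loses CO2 on heating. The real difficulty is the contiguous C-A1/C-A2/C-A6 substitution with two differentiated ring A oxygens, together with carrying the ketone through acid activation and ester formation. The key step uses the fact that C-A1 (acyl carbon attached) and C-A6 (benzylic CH2 attached) are neighbours and that C-A1 also neighbours the oxygen-bearing C-A2. That is the pattern a 3-alkoxyaryne acquires when a carbanion adds to the aryne carbon remote from the alkoxy group and the resulting aryl anion captures an acyl group. The two ring A oxygens can then be told apart because only the one at C-A2 can chelate the carbonyl on C-A1.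

## Logic of the disconnections

24 is first traced to 23 and 22 without cutting the skeleton. Two O–CH2Ph bonds are added (on the oxygen at C-A2 and on the carboxyl at C-B1), and the ketone C=O is exchanged for the two C–O bonds of a dioxolane. The reason is that the free ketone would attack any activated form of the ring A acid, and a neutral hydrogenolysis is the gentlest possible last step for an acid-, base- and heat-sensitive product. The gain is a fully masked depside. The demand is a ketal hydrolysis mild enough to spare the aryl ester, and a hydrogenolysis that leaves the ketone alone.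

22 is cut at the ester bond between the carbonyl carbon on C-A1 and the oxygen on C-B4, giving 19 and 21. This is the only bond joining the two rings, so the cut halves the molecule. The forward esterification must activate a 2,6-disubstituted benzoic acid and must choose the hydroxyl at C-B4 over the one at C-B2. The second point rests on the hydrogen bond that ties the C-B2 hydroxyl to the ester carbonyl in 21.

21 is cut at the benzyl–oxygen bond of its ester and goes back to 20, which is purchasable. The forward step must alkylate the carboxylate only and must stay cold enough to avoid decarboxylation.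

19 goes back to 18 (O–CH3 bond of the ester) and 17 (ketal C–O bonds). 17 is then cut at the C–C bond between the ketone carbon and the first carbon of the pentyl chain, giving 14 and 16, the latter made from 15. This cut turns the side chain into a two-carbon acyl arm on C-A6, exactly what the key step delivers. The forward addition must stop at the ketone and must not touch the hindered ring ester.

14 goes back through 13, 12 and 11 to 10 by functional group changes only: the O–benzyl bond at C-A2, the amide C–N bond, the O–CH3 bond at C-A2 and the O–C bond of the tert-butyl ester. The methyl ether at C-A2 is exchanged for a benzyl ether at this early stage, where a single carbonyl sits next to a single methoxy group. No Lewis acid is then needed once the aryl ester and the ketal are in place. The forward demand is a chelation-controlled demethylation that leaves the C-A4 ether intact.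

10 is cut at two bonds at once, C-A6–CH2 and C-A1–C(=O), which leads to 9 and 8. The gain is the largest of the route: a tetrasubstituted benzene with three adjacent, differentiated substituents becomes a symmetrical aryne precursor and a purchasable malonate. The forward step must add the carbanion to the aryne carbon remote from the methoxy group and must transfer the methyl ester carbonyl and not the tert-butyl one.

9 goes back to 7 (C–Si and C–O triflate bonds), and 7 through 6, 5, 4, 3 and 2 to 1 (O–S bond, C–Si bond, carbamate C–O bond). Because 1 is symmetrical, both positions ortho to the carbamate are the same, so the silylation has only one possible outcome next to the directing group. The N–H carbamate is chosen because it can be removed by base without acid, which an electron-rich arylsilane would not tolerate.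

## Other disconnections considered

Alternative 1: The cut goes through ring A. The C-A1–C-A2 and C-A5–C-A6 bonds are broken, so that C-A1 and C-A6 come from the triple bond of an aryl ynoate already esterified to ring B, benzyl 2-hydroxy-6-pentyl-4-{[4-(2-pentyl-1,3-dioxolan-2-yl)but-2-ynoyl]oxy}benzoate A2. C-A2 to C-A5 come from 1,3-dimethoxy-1-(trimethylsilyloxy)buta-1,3-diene A3. In the forward step A3 would add across the alkyne (a Diels–Alder reaction or its stepwise Michael/Claisen-type equivalent), the CH2 terminus of the diene bonding to the beta carbon (C-A6) and the ketene acetal carbon to the alpha carbon (C-A1). Loss of methanol and of the silyl group would then aromatise ring A to the ketal-protected benzyl ester A1.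
- In its favour: the hydroxyl at C-A2 and the methyl ether at C-A4 would leave the step already differentiated; the depside ester would be made from an unhindered ynoic acid and not from a 2,6-disubstituted benzoic acid; and compound A1 would be only a ketal hydrolysis and a hydrogenolysis away from 24.
- Against it here: the dienophile is a beta-alkyl-substituted ynoate, a class that reacts sluggishly and needs heat; the aryl ester of A2 is an acylating agent towards the nucleophilic diene and towards the methanol released; the free hydroxyl at C-B2 can protonate A3 or be silylated by it; and the propargylic CH2 can isomerise to an allene.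
- Structure: the alternative is the better on the C-A2/C-A4 oxygen pattern (no BCl3 step, no benzyl ether on ring A) and on avoiding a hindered esterification. The chosen plan is the better in keeping the sensitive aryl ester out of the ring-forming step.
- Mechanism: both fix regiochemistry by polarisation. The aryne insertion is expected to be fast at or below 80 °C, whereas a cycloaddition on a fully substituted alkyne is the less dependable of the two.
- Step economy: after its key step the alternative is clearly shorter (two steps against ten), but A2 needs a separate multi-step assembly of its ketal-bearing acyl part, so the totals are expected to be about equal.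

Alternative 2: The cut is in ring B, at the C-B1–C-B6 and C-B2–C-B3 bonds, which takes ring B back to dibenzyl malonate A5 and (E)-non-3-en-2-one A6. Forward, the sodium enolate of A5 (NaH) would add to the beta carbon of A6 (Michael addition). The methyl ketone enolate would then close on one benzyl ester (Claisen/Dieckmann-type, 6-exo-trig) to give racemic trans benzyl 2-hydroxy-4-oxo-6-pentylcyclohex-2-ene-1-carboxylate A4. A4 would be acylated on the oxygen at C-B4 with 19 and only then dehydrogenated to the arene, arriving at 22.
- In its favour: bulk starting materials, a robust one-flask sequence that makes two bonds and the ring, and independence from 20, which is costly and decarboxylates easily. The two stereocentres of A4 are of no consequence because aromatisation erases them.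
- Against it here: it solves ring B, which the chosen plan obtains in one step from a purchasable acid, and leaves ring A untouched. O-acylation of a cyclic 1,3-dione is ambident (oxygen at C-B2, oxygen at C-B4, carbon C-B3), and the acyl group of such an enol ester can migrate. The dehydrogenation (halogenation–elimination or a quinone oxidant) would have to spare the electron-rich ring A and the benzylic CH2 groups.
- Structure: equal to the chosen plan in that no lasting stereocentre is involved, and better in the cost of materials. It is worse in that the depside ester would have to survive an oxidation.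
- Mechanism: the Michael–Claisen step is as secure as anything in the chosen plan. The weak point is the late aromatisation, for which the chosen plan has no counterpart because ring B is aromatic from the start.
- Step economy: at least two steps more for ring B. A sensible use of this chemistry would be to aromatise A4 before any acylation, which would make it a supply route to 21 when 20 is not at hand.

Alternative 3: The cut is again in ring B, at the C-B3–C-B4 and C-B5–C-B6 bonds. C-B3, C-B2, C-B1 and C-B6 come from C3 to C6 of the 2-pyrone benzyl 4-(benzyloxy)-2-oxo-6-pentyl-2H-pyran-5-carboxylate A8, and C-B4 and C-B5 from the silyl ketene acetal tert-butyl[(1-methoxyethenyl)oxy]dimethylsilane A9. Forward, A9 would add across C3 and C6 of A8 (inverse-electron-demand Diels–Alder, CH2 to C6, acetal carbon to C3). The bicyclic lactone would lose CO2, and fluoride work-up would expel methoxide and the silyl group to give benzyl 2-(benzyloxy)-4-hydroxy-6-pentylbenzoate A7.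
- In its favour: A7 has the hydroxyl at C-B4 free and the one at C-B2 blocked, so the depside coupling could not go to the wrong oxygen. The aromatisation is built into the step, and 20 is not needed.
- Against it here: A8 is not purchasable and would take several steps from a beta-keto ester. Its C6 carries the pentyl group and its C4 an alkoxy donor, both of which lower its reactivity towards A9. CO2 extrusion needs heat, and the ketene acetal can also add in a conjugate sense and open the lactone.
- Structure: on regiocontrol of the coupling this alternative is the better, since it does not depend on the hydrogen bond that deactivates the C-B2 hydroxyl in 21. The extra benzyl ether would fall off in the same final hydrogenolysis, so the end game is equal.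
- Mechanism: cycloaddition with CO2 loss is a sound, well-understood sequence, comparable in reliability to the aryne insertion, but it is spent on the easier ring.
- Step economy: clearly worse, with several steps for a fragment that the chosen plan reaches in one. Ring A would still have to be made, most sensibly by the chosen key step.

Key step: step 4

Remark on the chemistry (assumption): compounds 1, 8, 15 and 20 are taken as purchasable, and the target has no stereocentre, so no step has to control configuration.

## Route

Step 1
Reactants: 1 3,5-dimethoxyphenol
Product: 2 3,5-dimethoxyphenyl N-(propan-2-yl)carbamate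
Conditions: i-PrNCO, Et3N (cat.), CH2Cl2, rt
Reagents that add atoms: isopropyl isocyanate, CC(C)N=C=O
Why: Base-catalysed addition of a phenol to an isocyanate (carbamoylation); it puts the strongest oxygen-based ortho-directing group on the ring in a form that base alone can later remove.

Step 2
Reactants: 2 3,5-dimethoxyphenyl N-(propan-2-yl)carbamate
Product: 5 3,5-dimethoxy-2-(trimethylsilyl)phenyl N-(propan-2-yl)carbamate, via N-silyl carbamate 3 (not isolated), via bis-silyl carbamate 4 (not isolated)
Conditions: TBSOTf, TMEDA, Et2O, 0 °C → rt; n-BuLi, TMEDA, −78 °C; Me3SiCl, −78 °C → rt; aq. NH4Cl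
Reagents that add atoms: chlorotrimethylsilane, C[Si](C)(C)Cl
Why: Directed ortho metalation: N-silylation turns the carbamate into a tertiary O-carbamate, which together with the neighbouring methoxy group directs lithiation to the carbon between them (the carbamate outranks the two methoxy groups that flank the other free position), and Me3SiCl traps the carbanion at −78 °C before any carbamoyl migration. The two ortho positions are equivalent by symmetry, and the N–Si bond is hydrolysed in the mild work-up.

Step 3
Reactants: 5 3,5-dimethoxy-2-(trimethylsilyl)phenyl N-(propan-2-yl)carbamate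
Product: 7 3,5-dimethoxy-2-(trimethylsilyl)phenyl trifluoromethanesulfonate, via silylphenol 6 (not isolated)
Conditions: DBU, Et2NH, MeCN, 40 °C; then PhNTf2, rt
Reagents that add atoms: N-phenylbis(trifluoromethanesulfonimide), O=S(=O)(N(c1ccccc1)S(=O)(=O)C(F)(F)F)C(F)(F)F
Why: E1cB cleavage of the N–H carbamate (the isocyanate is expelled and trapped by Et2NH as a urea) frees the phenoxide without acid, which would protodesilylate this electron-rich arylsilane; the phenoxide is then O-sulfonylated in the same flask by PhNTf2.

Step 4
Reactants: 7 3,5-dimethoxy-2-(trimethylsilyl)phenyl trifluoromethanesulfonate; 8 tert-butyl methyl malonate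
Product: 10 methyl 2-(2-tert-butoxy-2-oxoethyl)-4,6-dimethoxybenzoate, via 3,5-dimethoxybenzyne 9 (not isolated)
Conditions: CsF (3 equiv), 8 (1.5 equiv), MeCN, 80 °C
Reagents that add atoms: none
Why: Fluoride attacks silicon in 7 and triflate leaves, which gives aryne 9; the caesium enolate of 8 then adds to the aryne carbon remote from the methoxy group (the carbon that carried the triflate, future C-A6), because the inductively withdrawing methoxy group distorts the triple bond and stabilises the negative charge that develops on the adjacent carbon (future C-A1). The aryl anion adds to the methyl ester carbonyl in a 4-exo-trig closure to a transient benzocyclobutene alkoxide, which opens by retro-aldol-type C–C cleavage to the tert-butyl ester enolate; protonation gives 10. The net change is insertion of the aryne into the C–C(=O) bond of the malonate, and no ring remains. The closest known reaction type is the fluoride-induced acyl-alkylation of arynes from 2-silylaryl triflates with malonates and beta-keto esters. No stereocentre is formed. Two selectivities are needed: the site of carbanion addition, secured by the single methoxy group next to the triple bond, and the choice of the methyl over the tert-butyl ester in the acyl transfer, secured by the much greater steric shielding and lower electrophilicity of the tert-butyl ester carbonyl. An excess of 8 should limit arylation of the product enolate by a second aryne.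

Step 5
Reactants: 10 methyl 2-(2-tert-butoxy-2-oxoethyl)-4,6-dimethoxybenzoate
Product: 12 2-[3-hydroxy-5-methoxy-2-(methoxycarbonyl)phenyl]acetic acid, via dimethoxy acid 11 (not isolated)
Conditions: TFA, CH2Cl2, rt; evaporate; BCl3 (3 equiv), CH2Cl2, −78 → 0 °C; H2O
Reagents that add atoms: none
Why: Acidolysis of the tert-butyl ester (loss of isobutene) spares the methyl ester and both aryl methyl ethers. BCl3 then binds the benzoate carbonyl and the adjacent C-A2 methoxy oxygen in a six-membered chelate, and chloride removes that methyl group only, since the C-A4 ether has no carbonyl neighbour (chelation-controlled demethylation).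

Step 6
Reactants: 12 2-[3-hydroxy-5-methoxy-2-(methoxycarbonyl)phenyl]acetic acid
Product: 13 methyl 2-hydroxy-4-methoxy-6-{2-[methoxy(methyl)amino]-2-oxoethyl}benzoate
Conditions: MeNHOMe·HCl, EDC·HCl, HOBt, N-methylmorpholine, CH2Cl2, 0 °C → rt
Reagents that add atoms: N,O-dimethylhydroxylamine hydrochloride, CNOC.Cl
Why: Carbodiimide amidation of the unhindered arylacetic acid; the phenol is hydrogen-bonded to the ester carbonyl and far less nucleophilic than the amine, and the flanked benzoate does not react.

Step 7
Reactants: 13 methyl 2-hydroxy-4-methoxy-6-{2-[methoxy(methyl)amino]-2-oxoethyl}benzoate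
Product: 14 methyl 2-(benzyloxy)-4-methoxy-6-{2-[methoxy(methyl)amino]-2-oxoethyl}benzoate
Conditions: BnBr, K2CO3, DMF, 40 °C
Reagents that add atoms: benzyl bromide, BrCc1ccccc1
Why: Williamson ether synthesis on the only acidic OH; carbonate is too weak to deprotonate the amide CH2, and the benzyl group will leave in the final hydrogenolysis together with the ring B benzyl ester.

Step 8
Reactants: 14 methyl 2-(benzyloxy)-4-methoxy-6-{2-[methoxy(methyl)amino]-2-oxoethyl}benzoate; 15 1-bromopentane
Product: 17 methyl 2-(benzyloxy)-4-methoxy-6-(2-oxoheptyl)benzoate, via pentylmagnesium bromide 16 (not isolated)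
Conditions: 15, Mg turnings, THF, rt → 40 °C; then 14, THF, −20 → 0 °C; aq. NH4Cl
Reagents that add atoms: none
Why: Weinreb ketone synthesis: the Grignard reagent adds once to the N-methoxy-N-methylamide and the magnesium chelate holds until work-up, so no tertiary alcohol forms; the ring ester, flanked on both sides, is too hindered to compete at low temperature.

Step 9
Reactants: 17 methyl 2-(benzyloxy)-4-methoxy-6-(2-oxoheptyl)benzoate
Product: 18 methyl 2-(benzyloxy)-4-methoxy-6-[(2-pentyl-1,3-dioxolan-2-yl)methyl]benzoate
Conditions: Me3SiOCH2CH2OSiMe3, TMSOTf (cat.), CH2Cl2, −78 → −20 °C; pyridine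
Reagents that add atoms: 1,2-bis(trimethylsilyloxy)ethane, C[Si](C)(C)OCCO[Si](C)(C)C
Why: TMSOTf-catalysed ketalisation with the bis-silyl ether of ethylene glycol runs cold and without free protic acid, so the keto ester has no opportunity to close to an isocoumarin; the dioxolane masks the ketone for the basic hydrolysis and the acid activation that follow.

Step 10
Reactants: 18 methyl 2-(benzyloxy)-4-methoxy-6-[(2-pentyl-1,3-dioxolan-2-yl)methyl]benzoate
Product: 19 2-(benzyloxy)-4-methoxy-6-[(2-pentyl-1,3-dioxolan-2-yl)methyl]benzoic acid
Conditions: KOH, DMSO/H2O, 90 °C; then aq. KH2PO4, 0 °C (pH 5)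
Reagents that add atoms: potassium hydroxide, [K+].[OH-]
Why: Saponification of a 2,6-disubstituted methyl benzoate needs poorly solvated hydroxide in DMSO and heat; the ketal, the benzyl ether and the aryl methyl ether are inert to base, and buffered acidification frees the acid without opening the ketal.

Step 11
Reactants: 20 olivetolic acid (2,4-dihydroxy-6-pentylbenzoic acid)
Product: 21 benzyl 2,4-dihydroxy-6-pentylbenzoate
Conditions: BnBr, KHCO3, DMF, rt
Reagents that add atoms: benzyl bromide, BrCc1ccccc1
Why: Hydrogen carbonate ionises only the carboxylic acid, so the carboxylate is alkylated and both phenols stay free (chemoselective carboxylate O-alkylation); room temperature avoids decarboxylation.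

Step 12
Reactants: 19 2-(benzyloxy)-4-methoxy-6-[(2-pentyl-1,3-dioxolan-2-yl)methyl]benzoic acid; 21 benzyl 2,4-dihydroxy-6-pentylbenzoate
Product: 22 benzyl 4-({2-(benzyloxy)-4-methoxy-6-[(2-pentyl-1,3-dioxolan-2-yl)methyl]benzoyl}oxy)-2-hydroxy-6-pentylbenzoate
Conditions: EDC·HCl, DMAP, CH2Cl2, 0 °C → rt
Reagents that add atoms: none
Why: Steglich esterification: DMAP carries the acyl group from the O-acylisourea to the phenol; the hydroxyl at C-B4 reacts because the one at C-B2 is locked in a hydrogen bond to the benzyl ester carbonyl and is crowded by it.

Step 13
Reactants: 22 benzyl 4-({2-(benzyloxy)-4-methoxy-6-[(2-pentyl-1,3-dioxolan-2-yl)methyl]benzoyl}oxy)-2-hydroxy-6-pentylbenzoate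
Product: 23 benzyl 4-{[2-(benzyloxy)-4-methoxy-6-(2-oxoheptyl)benzoyl]oxy}-2-hydroxy-6-pentylbenzoate
Conditions: PPTS, acetone/H2O, 50 °C
Reagents that add atoms: water, O
Why: Mild acid-catalysed ketal hydrolysis regenerates the ketone; pyridinium tosylate should leave the esters and benzyl groups alone, and acid is used because base would enolise the benzylic ketone onto the aryl ester.

Step 14
Reactants: 23 benzyl 4-{[2-(benzyloxy)-4-methoxy-6-(2-oxoheptyl)benzoyl]oxy}-2-hydroxy-6-pentylbenzoate
Product: 24 2-hydroxy-4-{[2-hydroxy-4-methoxy-6-(2-oxoheptyl)benzoyl]oxy}-6-pentylbenzoic acid (target)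
Conditions: H2 (1 atm), 10% Pd/C, EtOAc, rt
Reagents that add atoms: none
Why: Hydrogenolysis cleaves the benzyl ether at C-A2 and the benzyl ester at C-B1 under neutral conditions; the ketone, the aryl ester and the aryl methyl ether are not reduced, and the sensitive product should need only filtration and evaporation.

## Compound list

1 | 3,5-dimethoxyphenol | COc1cc(O)cc(OC)c1 | starting material
2 | 3,5-dimethoxyphenyl N-(propan-2-yl)carbamate | COc1cc(OC)cc(OC(=O)NC(C)C)c1 | intermediate
3 | 3,5-dimethoxyphenyl N-(tert-butyldimethylsilyl)-N-(propan-2-yl)carbamate | COc1cc(OC)cc(OC(=O)N(C(C)C)[Si](C)(C)C(C)(C)C)c1 | intermediate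
4 | 3,5-dimethoxy-2-(trimethylsilyl)phenyl N-(tert-butyldimethylsilyl)-N-(propan-2-yl)carbamate | COc1cc(OC)c([Si](C)(C)C)c(OC(=O)N(C(C)C)[Si](C)(C)C(C)(C)C)c1 | intermediate
5 | 3,5-dimethoxy-2-(trimethylsilyl)phenyl N-(propan-2-yl)carbamate | COc1cc(OC)c([Si](C)(C)C)c(OC(=O)NC(C)C)c1 | intermediate
6 | 3,5-dimethoxy-2-(trimethylsilyl)phenol | COc1cc(O)c([Si](C)(C)C)c(OC)c1 | intermediate
7 | 3,5-dimethoxy-2-(trimethylsilyl)phenyl trifluoromethanesulfonate | COc1cc(OC)c([Si](C)(C)C)c(OS(=O)(=O)C(F)(F)F)c1 | intermediate
8 | tert-butyl methyl malonate | COC(=O)CC(=O)OC(C)(C)C | starting material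
9 | 3,5-dimethoxybenzyne | COC1=CC(OC)=CC#C1 | intermediate
10 | methyl 2-(2-tert-butoxy-2-oxoethyl)-4,6-dimethoxybenzoate | COC(=O)c1c(OC)cc(OC)cc1CC(=O)OC(C)(C)C | intermediate
11 | 2-[3,5-dimethoxy-2-(methoxycarbonyl)phenyl]acetic acid | COC(=O)c1c(OC)cc(OC)cc1CC(=O)O | intermediate
12 | 2-[3-hydroxy-5-methoxy-2-(methoxycarbonyl)phenyl]acetic acid | COC(=O)c1c(O)cc(OC)cc1CC(=O)O | intermediate
13 | methyl 2-hydroxy-4-methoxy-6-{2-[methoxy(methyl)amino]-2-oxoethyl}benzoate | COC(=O)c1c(O)cc(OC)cc1CC(=O)N(C)OC | intermediate
14 | methyl 2-(benzyloxy)-4-methoxy-6-{2-[methoxy(methyl)amino]-2-oxoethyl}benzoate | COC(=O)c1c(OCc2ccccc2)cc(OC)cc1CC(=O)N(C)OC | intermediate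
15 | 1-bromopentane | CCCCCBr | starting material
16 | pentylmagnesium bromide | CCCCC[Mg]Br | intermediate
17 | methyl 2-(benzyloxy)-4-methoxy-6-(2-oxoheptyl)benzoate | CCCCCC(=O)Cc1cc(OC)cc(OCc2ccccc2)c1C(=O)OC | intermediate
18 | methyl 2-(benzyloxy)-4-methoxy-6-[(2-pentyl-1,3-dioxolan-2-yl)methyl]benzoate | CCCCCC1(Cc2cc(OC)cc(OCc3ccccc3)c2C(=O)OC)OCCO1 | intermediate
19 | 2-(benzyloxy)-4-methoxy-6-[(2-pentyl-1,3-dioxolan-2-yl)methyl]benzoic acid | CCCCCC1(Cc2cc(OC)cc(OCc3ccccc3)c2C(=O)O)OCCO1 | intermediate
20 | olivetolic acid (2,4-dihydroxy-6-pentylbenzoic acid) | CCCCCc1cc(O)cc(O)c1C(=O)O | starting material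
21 | benzyl 2,4-dihydroxy-6-pentylbenzoate | CCCCCc1cc(O)cc(O)c1C(=O)OCc1ccccc1 | intermediate
22 | benzyl 4-({2-(benzyloxy)-4-methoxy-6-[(2-pentyl-1,3-dioxolan-2-yl)methyl]benzoyl}oxy)-2-hydroxy-6-pentylbenzoate | CCCCCC1(Cc2cc(OC)cc(OCc3ccccc3)c2C(=O)Oc2cc(O)c(C(=O)OCc3ccccc3)c(CCCCC)c2)OCCO1 | intermediate
23 | benzyl 4-{[2-(benzyloxy)-4-methoxy-6-(2-oxoheptyl)benzoyl]oxy}-2-hydroxy-6-pentylbenzoate | CCCCCC(=O)Cc1cc(OC)cc(OCc2ccccc2)c1C(=O)Oc1cc(O)c(C(=O)OCc2ccccc2)c(CCCCC)c1 | intermediate
24 | 2-hydroxy-4-{[2-hydroxy-4-methoxy-6-(2-oxoheptyl)benzoyl]oxy}-6-pentylbenzoic acid | CCCCCC(=O)Cc1cc(OC)cc(O)c1C(=O)Oc1cc(O)c(C(=O)O)c(CCCCC)c1 | target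

## Step count and least certain steps

Total: 14 steps. Longest linear sequence: 13 steps (steps 1 to 10 and 12 to 14); ring B needs one step (step 11).

Step 4 (key step). The most likely failures are acyl transfer to the tert-butyl ester carbonyl in competition with the methyl ester, protonation of the aryl anion before it reaches either carbonyl (plain alpha-arylation), and arylation of the product enolate by a second aryne. All three stem from the short life of the aryl anion and from the only moderate steric difference between the two esters. Fallback: starting from 7, the same fluoride-induced insertion would be run with symmetrical dimethyl malonate, which removes the question of which ester migrates, to give methyl 2-(2-methoxy-2-oxoethyl)-4,6-dimethoxybenzoate F1. The two esters would then be told apart by rate of hydrolysis: LiOH (1 equiv) in THF/H2O at 0 °C should cleave only the unhindered aliphatic ester. This returns to the route at 11, which then takes the BCl3 treatment of step 5.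

Step 8. The Grignard reagent may deprotonate the benzylic CH2 between the arene and the amide carbonyl in place of adding to it, which would return 14 on work-up; attack at the ring ester is the lesser risk. Fallback: starting from 12, EtSH, EDC·HCl and catalytic DMAP should give the thioester methyl 2-[2-(ethylsulfanyl)-2-oxoethyl]-6-hydroxy-4-methoxybenzoate F2. Pentylzinc bromide F3, made from 15 with Zn dust and LiCl in THF, would be coupled with F2 under PdCl2(PPh3)2 catalysis (Fukuyama coupling, a non-basic nucleophile) to give methyl 2-hydroxy-4-methoxy-6-(2-oxoheptyl)benzoate F4. Ketalisation as in step 9 should give methyl 2-hydroxy-4-methoxy-6-[(2-pentyl-1,3-dioxolan-2-yl)methyl]benzoate F5, and benzylation (BnBr, K2CO3, DMF) returns to the route at 18.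

Step 10. Hydroxide addition to the ester carbonyl may stall because both ortho positions are occupied, and forcing the temperature invites cleavage of the benzyl ether. Fallback: starting from 18, the ester would be cleaved at its methyl carbon and not at the carbonyl, by SN2 demethylation with n-PrSLi in DMF at rt to 50 °C followed by buffered acidification. This returns to the route at 19 and makes no new compound (F0).

Step 12. Acyl transfer from the hindered O-acylisourea may be slower than its rearrangement to the N-acylurea, and some acylation at the C-B2 oxygen or at both oxygens is conceivable. Fallback: starting from 19, the neutral chloroenamine reagent 1-chloro-N,N,2-trimethylprop-1-en-1-amine in CH2Cl2 at 0 °C should give 2-(benzyloxy)-4-methoxy-6-[(2-pentyl-1,3-dioxolan-2-yl)methyl]benzoyl chloride F6 without freeing acid that would open the ketal. F6 would be added to 21 with Et3N and catalytic DMAP, returning to the route at 22.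

Step 13. Once the ketone is free, its enol or hemiketal oxygen may close onto the aryl ester carbonyl under acid and expel the ring B phenol (isocoumarin formation); milder acid may leave the ketal unhydrolysed. Fallback: the ketone would be carried through the coupling as a dithioketal that is removed without acid. Starting from 17, ethane-1,2-dithiol with catalytic iodine in CH2Cl2 should give methyl 2-(benzyloxy)-4-methoxy-6-[(2-pentyl-1,3-dithiolan-2-yl)methyl]benzoate F7. Hydrolysis as in step 10 should give 2-(benzyloxy)-4-methoxy-6-[(2-pentyl-1,3-dithiolan-2-yl)methyl]benzoic acid F8, and coupling with 21 as in step 12 should give benzyl 4-({2-(benzyloxy)-4-methoxy-6-[(2-pentyl-1,3-dithiolan-2-yl)methyl]benzoyl}oxy)-2-hydroxy-6-pentylbenzoate F9. Alkylative hydrolysis (MeI, CaCO3, MeCN/H2O, 40 °C) would then return to the route at 23.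

## Further compounds

F1 | step 4 | methyl 2-(2-methoxy-2-oxoethyl)-4,6-dimethoxybenzoate | COC(=O)Cc1cc(OC)cc(OC)c1C(=O)OC
F2 | step 8 | methyl 2-[2-(ethylsulfanyl)-2-oxoethyl]-6-hydroxy-4-methoxybenzoate | CCSC(=O)Cc1cc(OC)cc(O)c1C(=O)OC
F3 | step 8 | pentylzinc bromide | CCCCC[Zn]Br
F4 | step 8 | methyl 2-hydroxy-4-methoxy-6-(2-oxoheptyl)benzoate | CCCCCC(=O)Cc1cc(OC)cc(O)c1C(=O)OC
F5 | step 8 | methyl 2-hydroxy-4-methoxy-6-[(2-pentyl-1,3-dioxolan-2-yl)methyl]benzoate | CCCCCC1(Cc2cc(OC)cc(O)c2C(=O)OC)OCCO1
F0 | step 10 | none | none
F6 | step 12 | 2-(benzyloxy)-4-methoxy-6-[(2-pentyl-1,3-dioxolan-2-yl)methyl]benzoyl chloride | CCCCCC1(Cc2cc(OC)cc(OCc3ccccc3)c2C(=O)Cl)OCCO1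
F7 | step 13 | methyl 2-(benzyloxy)-4-methoxy-6-[(2-pentyl-1,3-dithiolan-2-yl)methyl]benzoate | CCCCCC1(Cc2cc(OC)cc(OCc3ccccc3)c2C(=O)OC)SCCS1
F8 | step 13 | 2-(benzyloxy)-4-methoxy-6-[(2-pentyl-1,3-dithiolan-2-yl)methyl]benzoic acid | CCCCCC1(Cc2cc(OC)cc(OCc3ccccc3)c2C(=O)O)SCCS1
F9 | step 13 | benzyl 4-({2-(benzyloxy)-4-methoxy-6-[(2-pentyl-1,3-dithiolan-2-yl)methyl]benzoyl}oxy)-2-hydroxy-6-pentylbenzoate | CCCCCC1(Cc2cc(OC)cc(OCc3ccccc3)c2C(=O)Oc2cc(O)c(C(=O)OCc3ccccc3)c(CCCCC)c2)SCCS1
A1 | alternative 1 | benzyl 2-hydroxy-4-({2-hydroxy-4-methoxy-6-[(2-pentyl-1,3-dioxolan-2-yl)methyl]benzoyl}oxy)-6-pentylbenzoate | CCCCCC1(Cc2cc(OC)cc(O)c2C(=O)Oc2cc(O)c(C(=O)OCc3ccccc3)c(CCCCC)c2)OCCO1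
A2 | alternative 1 | benzyl 2-hydroxy-6-pentyl-4-{[4-(2-pentyl-1,3-dioxolan-2-yl)but-2-ynoyl]oxy}benzoate | CCCCCC1(CC#CC(=O)Oc2cc(O)c(C(=O)OCc3ccccc3)c(CCCCC)c2)OCCO1
A3 | alternative 1 | 1,3-dimethoxy-1-(trimethylsilyloxy)buta-1,3-diene (ketene acetal geometry not defined) | COC(=C)C=C(OC)O[Si](C)(C)C
A4 | alternative 2 | racemic trans benzyl 2-hydroxy-4-oxo-6-pentylcyclohex-2-ene-1-carboxylate (one enantiomer drawn) | CCCCC[C@@H]1CC(=O)C=C(O)[C@H]1C(=O)OCc1ccccc1
A5 | alternative 2 | dibenzyl malonate | O=C(CC(=O)OCc1ccccc1)OCc1ccccc1
A6 | alternative 2 | (E)-non-3-en-2-one | CCCCC/C=C/C(C)=O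
A7 | alternative 3 | benzyl 2-(benzyloxy)-4-hydroxy-6-pentylbenzoate | CCCCCc1cc(O)cc(OCc2ccccc2)c1C(=O)OCc1ccccc1
A8 | alternative 3 | benzyl 4-(benzyloxy)-2-oxo-6-pentyl-2H-pyran-5-carboxylate | CCCCCc1oc(=O)cc(OCc2ccccc2)c1C(=O)OCc1ccccc1
A9 | alternative 3 | tert-butyl[(1-methoxyethenyl)oxy]dimethylsilane | C=C(OC)O[Si](C)(C)C(C)(C)C
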